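Abbreviations used throughout: ArO = [7-methoxy-4-oxo-2-(2-phenylethyl)-4H-chromen-6-yl]oxy; PMB = 4-methoxybenzyl. Chromone numbering (C4a, C5–C8, C8a) is used for the carbocycle at every stage.

## The problem

The target is an unsymmetrical ether dimer of two 2-(2-phenylethyl)chromones. C8 of a 5,6,7,8-tetrahydrochromone is bound through oxygen to C6 of an aromatic 7-methoxychromone. The saturated ring carries four contiguous oxygenated stereocentres, (5S,6R,7S,8S), related 5,6-trans, 6,7-trans and 7,8-cis. The cis relation at C7/C8 rules out opening a 7,8-epoxide with the phenol, so the aryl–oxygen bond must be made on an existing C8 carbinol with retention. C6, C7 and C8 are best taken together from one chiral source. C5 can then be set last, because a nucleophile entering C5 of a C4a=C5 enone anti to the C6 ether gives the trans relation.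

Several groups will not survive rough treatment:
- The C5–O bond ionises easily, because the cation is stabilised through C4a=C8a by O1.
- C8–H is α to the aryloxy group and vinylogously α to the C4 carbonyl, so base can epimerise C8 or expel the C7 oxygen and aromatise the ring.
- Both γ-pyranones accept nucleophiles at C2 and are acidic at the 2-methylene group.

Hydrogenolysis and strong Lewis acids are therefore poor choices for the last deprotection.

The feature that opens the route is a sugar correspondence. C6, C7 and C8 with their oxygens have the configuration of C2, C3 and C4 of D-altrose, C8a and C4a correspond to C5 and C6 of the sugar, and C5 to C1. The aryl ether sits on O4, the one hydroxyl that 4,6-acetal chemistry of a pyranoside sets apart from the others.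

## Retrosynthesis

**25 to 24.** The three free hydroxyls of target 25 are unmasked last from the tris-PMB ether 24 by cutting three O–CH2Ar bonds. PMB is preferred to benzyl because its removal with DDQ is oxidative and near neutral. Benzyl would need hydrogenolysis, which threatens the allylic C5–O and C8–OAr bonds and the pyranone double bonds, or a boron halide, which threatens ionisation at C5. The forward step must leave the electron-poor chromone arenes untouched.

**24 to 22.** The pyranone O1–C2 bond and the C5–O bond are cut together, leading to the 2-alkynoyl cyclohexenone 22 and 4-methoxybenzyl alcohol. The neighbouring cut, C-acylation of a ketone that already carries the C5 oxygen, would pass through an enolate with a β-leaving group and an ambiguous choice between C4a and C8. In 22 the C4a position is defined by the alkene. The forward reaction must add the alkoxide to C5 in preference to the ynone, anti to the C6 ether, and close the enolate oxygen 6-endo on the alkyne.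

**22 to 20 and 21.** The C4a–C4 and C3–C4 bonds are cut to the α-iodoenone 20, carbon monoxide and 4-phenyl-1-butyne 21. This keeps the three-carbon unit of the pyranone as one commercial alkyne. The forward coupling must insert carbon monoxide faster than it couples the alkyne directly. Removal of the iodine from 20 gives the enone 19, which is iodinated regiospecifically at the α-carbon.

**19 to 16.** The C4a–C5 bond of enone 19 is cut by the Ferrier carbocyclisation transform to the hex-5-enopyranoside 16. This is the central simplification: the six-membered carbocycle with three correctly placed oxygenated stereocentres becomes a pyranoside of D-altrose bearing the aryl ether at O4. Closing C5–C6 or C7–C8 instead would require building those stereocentres rather than buying them. The forward reaction must form the ring without losing the aryloxy group and deliver the enone without epimerising the aryloxy carbon.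

**16 to 15 and 7.** The O4–aryl bond is cut to the enopyranoside alcohol 15 and the aryl(trimethoxyphenyl)iodonium salt 7. Arylation of the alkoxide does not touch C4, so the configuration is retained. The alternatives are SN2 displacement at C4 of a 4-epimeric sulfonate by the phenoxide, or a nucleophilic aromatic substitution that the unactivated C6 position of the chromone does not allow. The forward step must transfer the chromonyl group and not the trimethoxyphenyl group.

**7 to 1 and 3.** The salt 7 comes from iodochromone 5. Its pyranone is cut at O1–C2 and C2–C3 to the iodo ketone 2 and ethyl 3-phenylpropanoate 3, and 2 comes from 2'-hydroxy-4'-methoxyacetophenone 1. Iodination before chromone formation is chosen because the free phenol of 1 directs the iodine para to itself, whereas the finished chromone offers C3, C6 and C8.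

**15 to 12.** The enol ether of 15 is cut to the primary iodide 14, and from there to the 4,6-diol 13 and the benzylidene acetal 12. Acetal cleavage followed by selective iodination of the primary hydroxyl frees O4 without any step on O4 itself. A radical bromination of the acetal would be shorter on paper but would not tolerate PMB ethers.

**12 to 8.** The altro configuration of 12 is traced through diol 11 and the manno epoxide 10 to methyl 4,6-O-benzylidene-α-D-glucopyranoside 8. Trans-diaxial opening of the rigid epoxide by hydroxide sets O2 and O3 as required. Only two steps separate a cheap gluco compound from the rare altro pattern.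

## Roads not taken

**Alternative 1:** Here C4–C4a and C3–C4 of both chromone halves are cut at once. The bis-iodide A2, an aryl iodide and an α-iodoenone in one molecule, is coupled twice with alkyne 21 under carbon monoxide with palladium–copper catalysis to give the bis-ynone A1, and no ring closes in that step.
- Merits: one operation serves both halves, and the aromatic chromone need not be carried through the O-arylation, where its acidic 2-methylene and electrophilic C2 are a liability. This is a real advantage in convergence and saves about two steps in the arene branch.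
- Weak points: A1 holds two ynones and a doubly activated enone. The fluoride needed to free the phenol would also strip the ring silyl ethers of a base-labile cyclohexenone. An alkoxide meant for C5 could add to the aryl ynone as well. Two different carbon–iodine bonds must both insert carbon monoxide completely.
- Comparison: the chosen plan gives up that step saving so that each pyranone is closed by a reaction suited to its own substrate, and so that the late intermediates never carry more than one ynone.

**Alternative 2:** The cut is C5–C6. A chiral secondary amino acid catalyst converts the C7 ketone of the racemic keto aldehyde A4 into its C6 enamine, which adds to the C5 aldehyde and closes the carbocycle to A3 while C8 epimerises to the reacting isomer.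
- Merits: no sugar, no mercury, both pyranones made early, and catalytic control of absolute configuration in a short sequence. It is clearly shorter than the chosen plan.
- Weak points: the 3-formyl-γ-pyranone in A4 is a strong acceptor at C2 and is likely to be opened by the amine catalyst. The enamine can form toward C8 as well as C6. The aldol product is a β-hydroxy ketone one dehydration from an aromatic ring. C7 must still be reduced with the hydroxyl cis to the aryl ether.
- Comparison: this route rests three of the four stereocentres on one untested dynamic resolution and one reduction, whereas the chosen plan takes C6–C8 from the sugar.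

**Alternative 3:** The pyranone is cut at C4–C4a and O1–C8a. The acylketene A8, released on heating the dioxinone A7, adds across the silyl enol ether A6, and loss of silanol gives the tri-O-silyl derivative A5 of the target.
- Merits: highly convergent, thermal and neutral, with no palladium step. The C5 oxygen is in place before the annulation, so no late addition to a fragile 2-acylenone is needed. In this respect it is better than the chosen plan.
- Weak points: A6 must be formed regioselectively from a ketone that has a β-silyloxy leaving group on one side and an acidic aryloxy carbon on the other. The cycloaddition of a hindered trisubstituted enol ether competes with dimerisation of A8 at high temperature.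
- Comparison: the chosen plan answers with a regiospecific entry to C4a through the enone and its α-iodide, at the price of setting C5 late.

Key step: step 11

Assumption: methyl 4,6-O-benzylidene-α-D-glucopyranoside (8), the benzaldehyde acetal of methyl α-D-glucopyranoside, is bought as such; the target is the (5S,6R,7S,8S) isomer.

## Route

Step 1
Reactants: 1 2'-hydroxy-4'-methoxyacetophenone
Product: 2 1-(2-hydroxy-5-iodo-4-methoxyphenyl)ethan-1-one
Conditions: NIS, CF3CO2H (cat.), MeCN, rt
Reagents that add atoms: N-iodosuccinimide, O=C1CCC(=O)N1I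
Why: Electrophilic aromatic iodination; the position para to the free phenol and ortho to the methoxy group is the most activated open site, the position between the two oxygens being hindered and the one beside the acetyl group deactivated.

Step 2
Reactants: 2 1-(2-hydroxy-5-iodo-4-methoxyphenyl)ethan-1-one; 3 ethyl 3-phenylpropanoate
Product: 5 6-iodo-7-methoxy-2-(2-phenylethyl)-4H-chromen-4-one, via diketone 4 (not isolated)
Conditions: NaH, THF, reflux; then conc. HCl, MeOH, reflux
Reagents that add atoms: none
Why: Crossed Claisen condensation of the phenoxide enolate with the ester gives the 1,3-diketone, which closes under acid by addition of the phenol and loss of water to the γ-pyranone; the aryl iodide is inert to both stages.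

Step 3
Reactants: 5 6-iodo-7-methoxy-2-(2-phenylethyl)-4H-chromen-4-one
Product: 7 [7-methoxy-4-oxo-2-(2-phenylethyl)-4H-chromen-6-yl](2,4,6-trimethoxyphenyl)iodonium 4-methylbenzenesulfonate, via iodane 6 (not isolated)
Conditions: mCPBA, TsOH·H2O, MeCN, 55 °C; then 1,3,5-trimethoxybenzene, rt
Reagents that add atoms: p-toluenesulfonic acid, Cc1ccc(S(=O)(=O)O)cc1; 1,3,5-trimethoxybenzene, COc1cc(OC)cc(OC)c1
Why: Oxidation of the aryl iodide to the trivalent-iodine hydroxy(tosyloxy) compound (Koser-type reagent) and electrophilic substitution of the electron-rich arene at iodine; this is the standard one-pot preparation of aryl(trimethoxyphenyl)iodonium salts.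

Step 4
Reactants: 8 methyl 4,6-O-benzylidene-α-D-glucopyranoside
Product: 10 methyl 2,3-anhydro-4,6-O-benzylidene-α-D-mannopyranoside, via tosylate 9 (not isolated)
Conditions: NaH, N-tosylimidazole, DMF, rt
Reagents that add atoms: none
Why: Selective sulfonylation of the more reactive O2 followed by intramolecular Williamson displacement by the O3 alkoxide with inversion at C2 gives the manno epoxide in one flask.

Step 5
Reactants: 10 methyl 2,3-anhydro-4,6-O-benzylidene-α-D-mannopyranoside
Product: 11 methyl 4,6-O-benzylidene-α-D-altropyranoside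
Conditions: KOH, H2O, DMSO, 100 °C
Reagents that add atoms: water, O
Why: Trans-diaxial (Fürst–Plattner) opening of the conformationally locked epoxide by hydroxide at C3 with inversion; together with the inversion at C2 in step 4 this sets the altro pattern, O2 up and O3 down.

Step 6
Reactants: 11 methyl 4,6-O-benzylidene-α-D-altropyranoside
Product: 12 methyl 4,6-O-benzylidene-2,3-bis-O-(4-methoxybenzyl)-α-D-altropyranoside
Conditions: NaH, PMBCl, n-Bu4NI (cat.), DMF, 0 °C to rt
Reagents that add atoms: 4-methoxybenzyl chloride, COc1ccc(CCl)cc1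
Why: Williamson etherification of both secondary hydroxyls; benzyl-type ethers do not migrate under the basic arylation used later.

Step 7
Reactants: 12 methyl 4,6-O-benzylidene-2,3-bis-O-(4-methoxybenzyl)-α-D-altropyranoside
Product: 13 methyl 2,3-bis-O-(4-methoxybenzyl)-α-D-altropyranoside
Conditions: camphorsulfonic acid (cat.), MeOH, rt
Reagents that add atoms: none
Why: Acid-catalysed transacetalisation to methanol removes the benzylidene group; PMB ethers and the methyl glycoside are stable to catalytic acid at room temperature.

Step 8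
Reactants: 13 methyl 2,3-bis-O-(4-methoxybenzyl)-α-D-altropyranoside
Product: 14 methyl 6-deoxy-6-iodo-2,3-bis-O-(4-methoxybenzyl)-α-D-altropyranoside
Conditions: I2, PPh3, imidazole, toluene, 60 °C
Reagents that add atoms: iodine, II
Why: Garegg–Samuelsson (Appel-type) iodination; the primary alkoxyphosphonium ion is displaced far faster than the secondary one, so O4 stays free.

Step 9
Reactants: 14 methyl 6-deoxy-6-iodo-2,3-bis-O-(4-methoxybenzyl)-α-D-altropyranoside
Product: 15 methyl 6-deoxy-2,3-bis-O-(4-methoxybenzyl)-α-D-arabino-hex-5-enopyranoside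
Conditions: DBU, THF, reflux
Reagents that add atoms: none
Why: E2 dehydroiodination of the primary iodide gives the exocyclic enol ether, the usual entry to 6-deoxyhex-5-enopyranosides; the free O4 hydroxyl is tolerated by the amidine base.

Step 10
Reactants: 15 methyl 6-deoxy-2,3-bis-O-(4-methoxybenzyl)-α-D-arabino-hex-5-enopyranoside; 7 [7-methoxy-4-oxo-2-(2-phenylethyl)-4H-chromen-6-yl](2,4,6-trimethoxyphenyl)iodonium 4-methylbenzenesulfonate
Product: 16 methyl 6-deoxy-2,3-bis-O-(4-methoxybenzyl)-4-O-[7-methoxy-4-oxo-2-(2-phenylethyl)-4H-chromen-6-yl]-α-D-arabino-hex-5-enopyranoside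
Conditions: t-BuOK (1.1 equiv), THF, 0 °C; then 7, 0 °C to rt
Reagents that add atoms: none
Why: Metal-free O-arylation of a secondary carbohydrate alkoxide with a diaryliodonium salt by ligand exchange at trivalent iodine and ligand coupling; the electron-rich trimethoxyphenyl group stays on iodine and the less electron-rich chromonyl group is transferred, and C4 keeps its configuration because its C–O bond is never broken.

Step 11
Reactants: 16 methyl 6-deoxy-2,3-bis-O-(4-methoxybenzyl)-4-O-[7-methoxy-4-oxo-2-(2-phenylethyl)-4H-chromen-6-yl]-α-D-arabino-hex-5-enopyranoside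
Product: 19 (4R,5S,6S)-6-(ArO)-4,5-bis[(4-methoxybenzyl)oxy]cyclohex-2-en-1-one, via hydroxy ketone 17 (not isolated), via mesylate 18 (not isolated)
Conditions: Hg(OCOCF3)2 (10 mol %), acetone/H2O (2:1), rt; then extraction into CH2Cl2, MsCl, Et3N, 0 °C
Reagents that add atoms: water, O
Why: Divalent mercury adds to the electron-rich exocyclic enol ether at sugar C6 and water adds at C5; the hemiketal opens and the methyl hemiacetal loses methanol, giving the C5-keto C1-aldehyde with mercury on C6. This mercurio ketone is a regiospecific enolate and adds to the aldehyde in a 6-(enolexo)-exo-trig aldol, forming the sugar C6–C1 bond (C4a–C5 of the target) and the cyclohexanone 17. The closest known reaction type is the Ferrier carbocyclisation of 6-deoxyhex-5-enopyranosides to 2-deoxyinososes with catalytic mercury trifluoroacetate. The new carbinol carbon forms as a mixture of epimers and is removed again, so no stereocentre is set; sugar C2, C3 and C4 are untouched. The selectivity needed is aldol before loss of an oxygen substituent: the aryloxy group is on the α' carbon and not β to the reacting enolate carbon, so it cannot leave by E1cB, and the neutral aqueous medium does not enolise toward the aryloxy carbon. Because the first stage is aqueous, the crude ketol is taken into dichloromethane before mesylation; E1cB loss of mesylate toward the only α-methylene then gives the conjugated enone. Low temperature and short contact with triethylamine should prevent epimerisation of the aryloxy carbon and aromatisation. The carbonyl oxygen of 19 comes from water, while the former ring oxygen leaves with the mesylate.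

Step 12
Reactants: 19 (4R,5S,6S)-6-(ArO)-4,5-bis[(4-methoxybenzyl)oxy]cyclohex-2-en-1-one
Product: 20 (4R,5S,6S)-6-(ArO)-2-iodo-4,5-bis[(4-methoxybenzyl)oxy]cyclohex-2-en-1-one
Conditions: I2, pyridine, CH2Cl2, 0 °C to rt
Reagents that add atoms: iodine, II
Why: α-Iodination of a cyclic enone by conjugate addition of pyridine, iodination of the enolate and elimination (Baylis–Hillman-type sequence), precedented on 4,5,6-trioxygenated cyclohexenones; it marks C4a regiospecifically.

Step 13
Reactants: 20 (4R,5S,6S)-6-(ArO)-2-iodo-4,5-bis[(4-methoxybenzyl)oxy]cyclohex-2-en-1-one; 21 4-phenyl-1-butyne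
Product: 22 (4R,5S,6S)-6-(ArO)-4,5-bis[(4-methoxybenzyl)oxy]-2-(5-phenylpent-2-ynoyl)cyclohex-2-en-1-one
Conditions: CO (1 atm), PdCl2(PPh3)2 (5 mol %), CuI (2 mol %), Et3N, THF, rt; product used at once
Reagents that add atoms: carbon monoxide, [C-]#[O+]
Why: Carbonylative Sonogashira coupling: oxidative addition of zerovalent palladium to the alkenyl iodide, insertion of carbon monoxide to the acylpalladium species and transfer of the copper acetylide; α-iodoenones are known to undergo palladium-catalysed carbonylation, and the reaction forms C4a–C4 and C4–C3.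

Step 14
Reactants: 22 (4R,5S,6S)-6-(ArO)-4,5-bis[(4-methoxybenzyl)oxy]-2-(5-phenylpent-2-ynoyl)cyclohex-2-en-1-one
Product: 24 (5S,6R,7S,8S)-8-(ArO)-5,6,7-tris[(4-methoxybenzyl)oxy]-2-(2-phenylethyl)-5,6,7,8-tetrahydro-4H-chromen-4-one, via enol 23 (not isolated)
Conditions: 4-MeOC6H4CH2OH (3 equiv), Cs2CO3 (0.2 equiv), THF, −20 to 0 °C
Reagents that add atoms: 4-methoxybenzyl alcohol, COc1ccc(CO)cc1
Why: Proposed new method: C5 of the 2-acylenone is activated by two carbonyl groups and is the most electrophilic carbon, so the alkoxide should add there reversibly, anti to the C6 ether (axial attack trans to the γ-substituent), which sets C5 as S; the resulting 1,3-diketone enolate holds the ring-ketone oxygen beside the ynone and closes 6-endo-dig to the 4-pyranone, an irreversible step that withdraws the adduct from the retro-Michael equilibrium and regenerates alkoxide on protonation; the closest known reaction types are the base-catalysed oxa-Michael addition of alcohols to alkylidene 1,3-dicarbonyl compounds and the base-mediated 6-endo-dig closure of 2-alkynoyl phenols and 2-alkynoyl ketone enols to chromones and 4-pyranones.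

Step 15
Reactants: 24 (5S,6R,7S,8S)-8-(ArO)-5,6,7-tris[(4-methoxybenzyl)oxy]-2-(2-phenylethyl)-5,6,7,8-tetrahydro-4H-chromen-4-one
Product: 25 (5S,6R,7S,8S)-5,6,7-trihydroxy-8-{[7-methoxy-4-oxo-2-(2-phenylethyl)-4H-chromen-6-yl]oxy}-2-(2-phenylethyl)-5,6,7,8-tetrahydro-4H-chromen-4-one
Conditions: DDQ (4 equiv), CH2Cl2/pH 7 phosphate buffer (10:1), 0 °C to rt
Reagents that add atoms: none
Why: Oxidative cleavage of PMB ethers by hydride abstraction at the benzylic carbon and hydrolysis of the oxocarbenium ion; the conditions are near neutral, do not ionise C5–O, and leave the chromone rings and the aryl ether alone.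

## Compound list

1 | 2'-hydroxy-4'-methoxyacetophenone | CC(=O)c1ccc(OC)cc1O | starting material
2 | 1-(2-hydroxy-5-iodo-4-methoxyphenyl)ethan-1-one | CC(=O)c1cc(I)c(OC)cc1O | intermediate
3 | ethyl 3-phenylpropanoate | CCOC(=O)CCc1ccccc1 | starting material
4 | 1-(2-hydroxy-5-iodo-4-methoxyphenyl)-5-phenylpentane-1,3-dione (not isolated) | COc1cc(O)c(cc1I)C(=O)CC(=O)CCc1ccccc1 | intermediate
5 | 6-iodo-7-methoxy-2-(2-phenylethyl)-4H-chromen-4-one | COc1cc2oc(CCc3ccccc3)cc(=O)c2cc1I | intermediate
6 | 6-[hydroxy(tosyloxy)iodo]-7-methoxy-2-(2-phenylethyl)-4H-chromen-4-one (not isolated) | COc1cc2oc(CCc3ccccc3)cc(=O)c2cc1I(O)OS(=O)(=O)c1ccc(C)cc1 | intermediate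
7 | [7-methoxy-4-oxo-2-(2-phenylethyl)-4H-chromen-6-yl](2,4,6-trimethoxyphenyl)iodonium 4-methylbenzenesulfonate | COc1cc2oc(CCc3ccccc3)cc(=O)c2cc1[I+]c1c(OC)cc(OC)cc1OC.Cc1ccc(S(=O)(=O)[O-])cc1 | intermediate
8 | methyl 4,6-O-[(R)-benzylidene]-α-D-glucopyranoside | CO[C@@H]1[C@H](O)[C@@H](O)[C@@H]2O[C@H](c3ccccc3)OC[C@H]2O1 | starting material
9 | methyl 4,6-O-benzylidene-2-O-(4-methylbenzenesulfonyl)-α-D-glucopyranoside (not isolated) | CO[C@@H]1[C@H](OS(=O)(=O)c2ccc(C)cc2)[C@@H](O)[C@@H]2O[C@H](c3ccccc3)OC[C@H]2O1 | intermediate
10 | methyl 2,3-anhydro-4,6-O-benzylidene-α-D-mannopyranoside | CO[C@@H]1[C@H]2O[C@H]2[C@@H]2O[C@H](c3ccccc3)OC[C@H]2O1 | intermediate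
11 | methyl 4,6-O-benzylidene-α-D-altropyranoside | CO[C@@H]1[C@@H](O)[C@H](O)[C@@H]2O[C@H](c3ccccc3)OC[C@H]2O1 | intermediate
12 | methyl 4,6-O-benzylidene-2,3-bis-O-(4-methoxybenzyl)-α-D-altropyranoside | CO[C@@H]1[C@@H](OCc2ccc(OC)cc2)[C@H](OCc2ccc(OC)cc2)[C@@H]2O[C@H](c3ccccc3)OC[C@H]2O1 | intermediate
13 | methyl 2,3-bis-O-(4-methoxybenzyl)-α-D-altropyranoside | CO[C@@H]1[C@@H](OCc2ccc(OC)cc2)[C@H](OCc2ccc(OC)cc2)[C@H](O)[C@@H](CO)O1 | intermediate
14 | methyl 6-deoxy-6-iodo-2,3-bis-O-(4-methoxybenzyl)-α-D-altropyranoside | CO[C@@H]1[C@@H](OCc2ccc(OC)cc2)[C@H](OCc2ccc(OC)cc2)[C@H](O)[C@@H](CI)O1 | intermediate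
15 | methyl 6-deoxy-2,3-bis-O-(4-methoxybenzyl)-α-D-arabino-hex-5-enopyranoside | CO[C@@H]1[C@@H](OCc2ccc(OC)cc2)[C@H](OCc2ccc(OC)cc2)[C@H](O)C(=C)O1 | intermediate
16 | methyl 6-deoxy-2,3-bis-O-(4-methoxybenzyl)-4-O-[7-methoxy-4-oxo-2-(2-phenylethyl)-4H-chromen-6-yl]-α-D-arabino-hex-5-enopyranoside | CO[C@@H]1[C@@H](OCc2ccc(OC)cc2)[C@H](OCc2ccc(OC)cc2)[C@H](Oc2cc3c(=O)cc(CCc4ccccc4)oc3cc2OC)C(=C)O1 | intermediate
17 | (2S,3S,4R,5RS)-2-(ArO)-5-hydroxy-3,4-bis[(4-methoxybenzyl)oxy]cyclohexan-1-one, both carbinol epimers (not isolated) | COc1cc2oc(CCc3ccccc3)cc(=O)c2cc1O[C@@H]1C(=O)CC(O)[C@@H](OCc2ccc(OC)cc2)[C@@H]1OCc1ccc(OC)cc1 | intermediate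
18 | 5-O-methanesulfonate of 17, both epimers (not isolated) | COc1cc2oc(CCc3ccccc3)cc(=O)c2cc1O[C@@H]1C(=O)CC(OS(C)(=O)=O)[C@@H](OCc2ccc(OC)cc2)[C@@H]1OCc1ccc(OC)cc1 | intermediate
19 | (4R,5S,6S)-6-(ArO)-4,5-bis[(4-methoxybenzyl)oxy]cyclohex-2-en-1-one | COc1cc2oc(CCc3ccccc3)cc(=O)c2cc1O[C@@H]1C(=O)C=C[C@@H](OCc2ccc(OC)cc2)[C@@H]1OCc1ccc(OC)cc1 | intermediate
20 | (4R,5S,6S)-6-(ArO)-2-iodo-4,5-bis[(4-methoxybenzyl)oxy]cyclohex-2-en-1-one | COc1cc2oc(CCc3ccccc3)cc(=O)c2cc1O[C@@H]1C(=O)C(I)=C[C@@H](OCc2ccc(OC)cc2)[C@@H]1OCc1ccc(OC)cc1 | intermediate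
21 | 4-phenyl-1-butyne | C#CCCc1ccccc1 | starting material
22 | (4R,5S,6S)-6-(ArO)-4,5-bis[(4-methoxybenzyl)oxy]-2-(5-phenylpent-2-ynoyl)cyclohex-2-en-1-one | COc1cc2oc(CCc3ccccc3)cc(=O)c2cc1O[C@@H]1C(=O)C(C(=O)C#CCCc2ccccc2)=C[C@@H](OCc2ccc(OC)cc2)[C@@H]1OCc1ccc(OC)cc1 | intermediate
23 | enol of (3S,4R,5S,6S)-6-(ArO)-3,4,5-tris[(4-methoxybenzyl)oxy]-2-(5-phenylpent-2-ynoyl)cyclohexan-1-one (not isolated) | COc1cc2oc(CCc3ccccc3)cc(=O)c2cc1O[C@@H]1C(O)=C(C(=O)C#CCCc2ccccc2)[C@H](OCc2ccc(OC)cc2)[C@@H](OCc2ccc(OC)cc2)[C@@H]1OCc1ccc(OC)cc1 | intermediate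
24 | (5S,6R,7S,8S)-8-(ArO)-5,6,7-tris[(4-methoxybenzyl)oxy]-2-(2-phenylethyl)-5,6,7,8-tetrahydro-4H-chromen-4-one | COc1cc2oc(CCc3ccccc3)cc(=O)c2cc1O[C@@H]1c2oc(CCc3ccccc3)cc(=O)c2[C@H](OCc2ccc(OC)cc2)[C@@H](OCc2ccc(OC)cc2)[C@@H]1OCc1ccc(OC)cc1 | intermediate
25 | (5S,6R,7S,8S)-5,6,7-trihydroxy-8-{[7-methoxy-4-oxo-2-(2-phenylethyl)-4H-chromen-6-yl]oxy}-2-(2-phenylethyl)-5,6,7,8-tetrahydro-4H-chromen-4-one | COc1cc2oc(CCc3ccccc3)cc(=O)c2cc1O[C@@H]1c2oc(CCc3ccccc3)cc(=O)c2[C@H](O)[C@@H](O)[C@@H]1O | target

## Step count and least certain steps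

Total step count: 15. Longest linear sequence: 12 steps (steps 4 to 15, from 8 to 25); the arene branch (steps 1 to 3) joins at step 10.

**Step 14 (oxa-Michael addition and pyranone closure).** Three things may go wrong.
- Deprotonation at C6 of the doubly activated enone, loss of the C7 ether and aromatisation of the carbocycle.
- Addition of the alkoxide to the ynone carbon in place of C5, or poor facial selectivity at C5.
- Epimerisation at C8 after ring closure, since that hydrogen is vinylogously acidic.

The fallback uses known reactions only. It sets out from 20 and comes back to the route at 25.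
- Nozaki–Hiyama–Kishi coupling (CrCl2, NiCl2 cat., DMF) of 20 with 5-phenylpent-2-ynal F1, made from 21 by lithiation and formylation, should give the allylic propargylic alcohol F2.
- Weitz–Scheffer epoxidation (t-BuOOH, DBU) should place the oxirane oxygen anti to the C6 ether and give the epoxy ketone F3, so that C5 is set by a known substrate-controlled reaction.
- Reductive opening of the α,β-epoxy ketone at C4a with sodium phenylselenide (PhSeSePh, NaBH4, AcOH, EtOH) should give the β-hydroxy ketone F4.
- MnO2 should oxidise only the propargylic alcohol to the enolised diketone F5, which closes 6-endo to the 5-hydroxy tetrahydrochromone F6.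
- DDQ then removes the two PMB groups to give 25.

**Step 11 (key step).** Mercury may be held by the chromone carbonyl and the oxymercuration may stall. The keto aldehyde may lose its β-alkoxy group before the aldol. During the dehydration, triethylamine may epimerise the aryloxy carbon or start aromatisation. The fallback sets out from 16 and comes back at 19. The Lewis-acid variant of the carbocyclisation with Ti(Oi-Pr)Cl3 in CH2Cl2 at −78 °C keeps the aglycone, works without water, and should give the β-methoxy ketone F7. Loss of methanol with DBU at 0 °C then gives 19 without a mesylation stage.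

**Step 13 (carbonylative coupling).** Direct alkynylation may outrun insertion of carbon monoxide at the electron-poor alkenylpalladium centre. Triethylamine may also deprotonate the product 22 and trigger loss of an ether group. The fallback sets out from 20 and comes back at 22. Chromium-mediated coupling of 20 with 5-phenylpent-2-ynal F1 gives the alcohol F2 under non-basic conditions, and Dess–Martin oxidation of F2 (NaHCO3, CH2Cl2) gives 22 immediately before step 14.

**Step 10 (O-arylation).** The alkoxide may deprotonate the 2-methylene group of the chromone or add to its C2 instead of exchanging at iodine. Transfer of the trimethoxyphenyl group would give the wrong ether. The fallback sets out from 15 and 5 and comes back at 16. It is a copper-catalysed Ullmann etherification of the alcohol 15 with the aryl iodide 5 (CuI, 3,4,7,8-tetramethyl-1,10-phenanthroline, Cs2CO3, toluene, 100 °C). This uses a weaker base and does not need the salt 7.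

## Further compounds

F1 | step 13 | 5-phenylpent-2-ynal | O=CC#CCCc1ccccc1
F2 | step 13 | (4R,5S,6S)-6-(ArO)-2-(1-hydroxy-5-phenylpent-2-yn-1-yl)-4,5-bis[(4-methoxybenzyl)oxy]cyclohex-2-en-1-one, both carbinol epimers | COc1cc2oc(CCc3ccccc3)cc(=O)c2cc1O[C@@H]1C(=O)C(C(O)C#CCCc2ccccc2)=C[C@@H](OCc2ccc(OC)cc2)[C@@H]1OCc1ccc(OC)cc1
F3 | step 14 | 4a,5-epoxide of F2 (chromone numbering) with the oxirane oxygen anti to the C6 ether | COc1cc2oc(CCc3ccccc3)cc(=O)c2cc1O[C@@H]1C(=O)[C@]2(C(O)C#CCCc3ccccc3)O[C@@H]2[C@@H](OCc2ccc(OC)cc2)[C@@H]1OCc1ccc(OC)cc1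
F4 | step 14 | (3S,4R,5S,6S)-6-(ArO)-3-hydroxy-2-(1-hydroxy-5-phenylpent-2-yn-1-yl)-4,5-bis[(4-methoxybenzyl)oxy]cyclohexan-1-one | COc1cc2oc(CCc3ccccc3)cc(=O)c2cc1O[C@@H]1C(=O)C(C(O)C#CCCc2ccccc2)[C@H](O)[C@@H](OCc2ccc(OC)cc2)[C@@H]1OCc1ccc(OC)cc1
F5 | step 14 | enol of (3S,4R,5S,6S)-6-(ArO)-3-hydroxy-4,5-bis[(4-methoxybenzyl)oxy]-2-(5-phenylpent-2-ynoyl)cyclohexan-1-one | COc1cc2oc(CCc3ccccc3)cc(=O)c2cc1O[C@@H]1C(O)=C(C(=O)C#CCCc2ccccc2)[C@H](O)[C@@H](OCc2ccc(OC)cc2)[C@@H]1OCc1ccc(OC)cc1
F6 | step 14 | (5S,6R,7S,8S)-8-(ArO)-5-hydroxy-6,7-bis[(4-methoxybenzyl)oxy]-2-(2-phenylethyl)-5,6,7,8-tetrahydro-4H-chromen-4-one | COc1cc2oc(CCc3ccccc3)cc(=O)c2cc1O[C@@H]1c2oc(CCc3ccccc3)cc(=O)c2[C@H](O)[C@@H](OCc2ccc(OC)cc2)[C@@H]1OCc1ccc(OC)cc1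
F7 | step 11 | (2S,3S,4R,5RS)-2-(ArO)-5-methoxy-3,4-bis[(4-methoxybenzyl)oxy]cyclohexan-1-one | COc1cc2oc(CCc3ccccc3)cc(=O)c2cc1O[C@@H]1C(=O)CC(OC)[C@@H](OCc2ccc(OC)cc2)[C@@H]1OCc1ccc(OC)cc1
F0 | step 10 | none | none
A1 | alternative 1 | bis-ynone: 2-(5-phenylpent-2-ynoyl)cyclohex-2-en-1-one with 4-O-tert-butyldimethylsilyl, 5-O-thexyldimethylsilyl and 6-[4-(tert-butyldimethylsilyloxy)-2-methoxy-5-(5-phenylpent-2-ynoyl)phenoxy] groups | COc1cc(O[Si](C)(C)C(C)(C)C)c(C(=O)C#CCCc2ccccc2)cc1O[C@@H]1C(=O)C(C(=O)C#CCCc2ccccc2)=C[C@@H](O[Si](C)(C)C(C)(C)C)[C@@H]1O[Si](C)(C)C(C)(C)C(C)C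
A2 | alternative 1 | bis-iodide: the 2-iodocyclohex-2-en-1-one of A1 with a 6-[4-(tert-butyldimethylsilyloxy)-5-iodo-2-methoxyphenoxy] group | COc1cc(O[Si](C)(C)C(C)(C)C)c(I)cc1O[C@@H]1C(=O)C(I)=C[C@@H](O[Si](C)(C)C(C)(C)C)[C@@H]1O[Si](C)(C)C(C)(C)C(C)C
A3 | alternative 2 | 7-oxo precursor of the target with free 5-hydroxyl and 6-O-tert-butyldimethylsilyl ether | COc1cc2oc(CCc3ccccc3)cc(=O)c2cc1O[C@@H]1c2oc(CCc3ccccc3)cc(=O)c2[C@H](O)[C@@H](O[Si](C)(C)C(C)(C)C)C1=O
A4 | alternative 2 | racemic 2-[1-(ArO)-3-(tert-butyldimethylsilyloxy)-2-oxopropyl]-3-formyl-6-(2-phenylethyl)-4H-pyran-4-one | COc1cc2oc(CCc3ccccc3)cc(=O)c2cc1OC(C(=O)CO[Si](C)(C)C(C)(C)C)c1oc(CCc2ccccc2)cc(=O)c1C=O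
A5 | alternative 3 | 5,6-bis-O-tert-butyldimethylsilyl 7-O-thexyldimethylsilyl derivative of the target | COc1cc2oc(CCc3ccccc3)cc(=O)c2cc1O[C@@H]1c2oc(CCc3ccccc3)cc(=O)c2[C@H](O[Si](C)(C)C(C)(C)C)[C@@H](O[Si](C)(C)C(C)(C)C)[C@@H]1O[Si](C)(C)C(C)(C)C(C)C
A6 | alternative 3 | trimethylsilyl enol ether (C8a=C4a) of the 8-(ArO)-5,6,7-trisilyloxy cyclohexanone | COc1cc2oc(CCc3ccccc3)cc(=O)c2cc1O[C@@H]1C(O[Si](C)(C)C)=C[C@H](O[Si](C)(C)C(C)(C)C)[C@@H](O[Si](C)(C)C(C)(C)C)[C@@H]1O[Si](C)(C)C(C)(C)C(C)C
A7 | alternative 3 | 2,2-dimethyl-6-(2-phenylethyl)-4H-1,3-dioxin-4-one | CC1(C)OC(CCc2ccccc2)=CC(=O)O1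
A8 | alternative 3 | 3-oxo-5-phenylpent-1-en-1-one (acylketene) | O=C=CC(=O)CCc1ccccc1
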